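0.0873 h⁻¹ is what I read for k, the fraction of the free G that turns into Q each hour, and it is the number to watch on repeating these runs. I get it from the last ash reading as the logarithm of G charged over G left, divided by the time, counting G left as the charge minus Q and so letting J take no G. The last birch reading gives 0.0870 h⁻¹ and the last elm reading 0.0740 h⁻¹, each from a Q reading with a scatter of 2 percentage points, so I treat Q formation as pseudo-first-order in G, leaving E out of the rate down to the 29% of that ash reading.

in all of them: E 0.80 M; D 0.1 mol%

| charge | G | J | remark | time |
|---|---|---|---|---|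
| elm | 0.53 equiv | 0.16 M | run made earlier |  |
| birch | 0.91 equiv | 0.16 M | run made earlier |  |
| ash | 1.3 equiv | 0.16 M | run made earlier |  |
| theta | 0.600 equiv | 0.160 M |  | 8.0 h |
| epsilon | 1.50 equiv | 0.160 M |  | 8.0 h |

| run | time / h | Q / % | E / % |
|---|---|---|---|
| elm | 1.00 | 5 | 80 |
| elm | 2.50 | 14 | 71 |
| elm | 3.00 | 13 | 68 |
| elm | 5.00 | 20 | 61 |
| elm | 6.00 | 19 | 59 |
| birch | 1.00 | 7 | 82 |
| birch | 2.50 | 21 | 62 |
| birch | 3.00 | 20 | 61 |
| birch | 5.00 | 33 | 48 |
| birch | 6.00 | 37 | 47 |
| ash | 0.500 | 7 | 86 |
| ash | 1.33 | 14 | 72 |
| ash | 2.50 | 25 | 56 |
| ash | 4.00 | 37 | 45 |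
| ash | 6.00 | 53 | 29 |

(scatter of a reading: 2 percentage points)

1. which of these there is most of at the end, counted by the E in it, theta (E / Q)
2. which of these there is most of at the end, counted by the E in it, epsilon (E / Q)
3. how much there is at the end of the one of these that leads, in percent of the E charged: theta
4. how much there is at the end of the one of these that leads, in percent of the E charged: epsilon

E + Q stands at 82.0% in that ash reading, close to 80.0%, which is the E left if J, charged at 20.0% of E, takes its equal amount. Two extreme flasks follow. In the first, J has finished and no Q has formed, so E is 80.0%. In the second, Q has formed as far as the charges allow: the limiting reagent changes from G to E at 0.800 equiv of G, so G limits theta, with Q at 60.0% and E at 20.0%, while E limits epsilon, with Q at 80.0%. The real flask at 8.0 h lies between them, and k places it: I reckon that 50.3% of the G has reacted by then, about half of its charge. For theta I reckon Q 30.2% and E 49.8%, so E leads. For epsilon the same step gives Q 75.4% and E 4.61%, so Q leads, but that E lies below the 29% of the last ash reading, so I take 75.4% as my ceiling and expect Q a little under it.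

The forecast names E for theta at 56% and Q for epsilon at 72%, on the ground that “J seems to lock up about 18–20% of E quickly, and probably about the same amount of G”, and its theta figure stands above mine.

Theta gives E 50.2% and Q 29.8%, and epsilon gives Q 70.2% and E 10.3%, which is 5.2 points under my ceiling.

    E + G + D → Q + D, rate k1*[E]*[G]*[D]/(1 + ([E]/sat1)) (49.3 mM, k = 2390 L² mol⁻² h⁻¹)
    E + J → L (k = 1.31 L mol⁻¹ h⁻¹)

The same k goes to theta read at 30 h instead of 8.0 h, with every amount held: the reckoning gives Q 55.6% and E 24.4%, so the lead passes to Q, and that flask holds Q 54.7% and E 25.3%.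

The runs come from a simulation with made-up constants, noise included.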